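**Conventions.** Ring positions of all cyclic compounds, and of the open-chain precursors that become the ring, follow the isochromene numbering of the target 21 (O2, C1, C3, C4, C4a, C5, C6, C7, C8, C8a). Compound numbers are those of the list after the steps.

## Analysis of the target

Target 21 is an azaphilone, a 6H-isochromene-6,8(7H)-dione. A pyran ring (O2, C1, C3, C4, C4a, C8a) is fused through C4a–C8a to a carbocycle (C4a, C5, C6, C7, C8, C8a), and the C1=C8a, C3=C4 and C4a=C5 double bonds with the C6 and C8 carbonyls form one cross-conjugated, electrophilic chromophore. C3 carries an (E)-3-acetoxyprop-1-enyl chain. C7 carries a methyl group and the ester oxygen of 2,4-dihydroxy-6-methylbenzoic (orsellinic) acid. C7 is the only stereocentre: it is quaternary, (S)-configured, lies between the two ring ketones, and has no neighbouring centre from which its configuration could be relayed. The chromophore is attacked at C1 by amines and other nucleophiles and does not survive base. The primary allylic acetate and the free resorcinol are further weak points. The tertiary ester of a doubly ortho-substituted benzoic acid is hard to make by acylation of a C7 alcohol. The difficulty is therefore twofold: fixing the absolute configuration of an isolated, fully substituted carbon, and attaching the hindered ester to it. The strategy rests on one structural feature. If O2, C3 and C4 are taken away, C7 sits between two constitutionally identical arms, C6–C5–C4a and C8–C8a–C1, each a ketone with a formyl carbon two atoms further out. The open-chain compound 10 thus has a mirror plane through C7, and the configuration of C7 is decided solely by which arm ends up as C8–C8a–C1.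

## Retrosynthetic reasoning

**21 from 20.** The two phenolic hydroxyls are unmasked last by cutting the two aryl acetal C–O bonds. Free resorcinol hydroxyls would interfere with the silylation, Lewis-acid and oxidation steps. The forward step must cleave two aryl acetals with acid while the allylic acetate, the tertiary ester and the pyranoquinone stay intact; the chromophore tolerates acid far better than base.

**20 from 19.** The C4a=C5 double bond is traced back to the 4a-H compound 19, in which C6 is a silyl enol ether. This makes C4a sp3, which is what a conjugate addition delivers. The forward step is a two-electron oxidation that removes hydride from C4a and the silyl group from O6.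

**19 from 16 and 15.** The pyran is opened at O2–C3 and at C4–C4a. C4a is β to the C1 and C8 carbonyl carbons of 16 and is the natural acceptor site. C3 and C4 with the complete side chain are the carbonyl and methyl carbons of ketone 14, activated as dienol ether 15. The forward sequence runs through 17 and 18: conjugate addition of the terminal carbon of 15 to C4a, then attack of the C1 enol oxygen on the C3 ketone and dehydration. Only the formyl oxygen can close this ring, so the regiochemistry of annulation is fixed by the skeleton. C7 is already set and plays no part.

**16 from 11.** The silyl group on O6 is a cap. The enol of 11 is acidic enough to protonate 15, so it is silylated first; the same silyl group later leaves in the oxidation to 20.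

**15 from 14, and 14 from 12 and 13.** Dienol ether 15 comes from enolisation of 14 toward its methyl group. Enone 14 is cut at its C=C bond into the alkylidene halves of 12 and 13, which gives the (E)-acetoxy enone in one step from two commodity alkenes.

**11 from 10.** This is the disconnection that carries the strategy: the C8a–C4a bond is cut, and the ring opens to the symmetric tetracarbonyl compound 10. No bond to C7 is involved, yet C7 becomes stereogenic in the forward step because the two arms take different roles. A chiral amine has to choose which arm acts as the nucleophile. The gain is that the carbocycle and the stereocentre arise together from an achiral, easily made chain that already carries the hindered ester.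

**10 from 9, and 9 from 7 and 8.** Each formylacetyl arm is an acetyl group extended by one carbon, so the C1–C8a and C4a–C5 bonds are cut. C7 of 7 has no hydrogen, so only the two methyl groups can condense with 8. Hydrolysis of the bis-enaminone 9 then reveals both aldehydes under acid, which avoids the basic conditions that would cleave a non-enolisable 1,3-diketone.

**7 from 5 and 6; 6 from 3 and 4; 3 from 1.** The C7–O bond is cut. The bond is formed by oxidative coupling of the central enol carbon of 5 with a carboxylate delivered from trivalent iodine in 6, not by acylating a tertiary alcohol with a hindered acid. Iodane 6 comes from ligand exchange between 4 and acid 3, and 3 from 1 by protection through the transient ester 2.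

## Alternatives that were turned down

**Alternative 1:** Here the orsellinate benzene ring itself is disconnected, at the two ring bonds that join the ester-bearing and methyl-bearing carbons to their neighbours. The ester oxygen at C7 is carried by a small alkynoate: A2 is the azaphilone with a but-2-ynoate at C7 in place of the orsellinate. In the forward key step, the triple bond of A2 undergoes [4+2] cycloaddition with the dimedone-derived bis(silyloxy)diene A3. The bicyclic adduct then expels its CMe2–CH2 bridge as a C4 alkene and leaves the bis(trimethylsilyl) ether A1, which mild desilylation would convert into 21.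
- For: the hard acylation of a tertiary alcohol by a doubly ortho-substituted acid is replaced by acylation with a slim ynoic acid. The polarisation of A3 (nucleophilic terminus remote from the bridge, bonding to the methyl-bearing alkyne carbon) gives the orsellinate substitution pattern. The silyl ethers of A1 come off under gentler conditions than the acetals of 20. On protecting groups this alternative is the stronger one.
- Against: cycloaddition and extrusion need prolonged heating in the presence of the finished pyranoquinone, which offers the very electron-rich A3 other electrophilic sites (C1, the C4a=C5–C6=O enone) and carries a heat-sensitive allylic acetate. A β-methyl ynoate is also a sluggish dienophile. Above all, the step does nothing for C7: A2 must already be a single enantiomer, so a separate asymmetric method and additional steps are needed.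
- Comparison: the chosen route creates the stereocentre and the carbocycle in one operation (step 5). It also avoids the hindered acylation, because the ester is installed in step 2 by C–O bond formation at an enol carbon.

**Alternative 2:** The C7–C8 bond is cut. The precursor A5 is a 4H-pyran-4-ylidene that bears the C8 aldehyde on C8a and a butane-2,3-dione unit (C6, C7 and the methyl group) attached through C5. In the forward key step a chiral triazolium-derived carbene adds to the aldehyde, and the resulting acyl-anion equivalent attacks the C7 ketone in a six-membered closure to give the tertiary alcohol A4.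
- For: intramolecular aldehyde–ketone benzoin closures with chiral triazolylidenes are an established route to cyclic tertiary α-ketols, and the stereocentre is formed directly by C–C bond formation at C7. Its precedent for enantiocontrol is closer than that of step 5.
- Against: the aldehyde of A5 is a vinylogous formate (C8a=C1–O2) and a poor electrophile for the carbene. A5 is an extended Michael acceptor that invites Stetter-type additions. The C6 ketone competes through a five-membered closure. The base needed to generate the carbene is unsuited to the pyran system. After the key step A4 still has to be esterified with the hindered acid, on a tertiary α-ketol that is prone to acyl shifts and retro-benzoin cleavage under base.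
- Comparison: the chosen route has the ester in place before any ring exists and puts its risk into enantioselection, not into a late acylation. Step counts are similar once the multi-step preparation of A5 is included.

**Alternative 3:** The pyran is disconnected at O2–C3 and C4–C4a in a cycloaddition sense, on a quinol ester A7 that bears formyl groups on both C8a and C5. With two formyl groups, the two enol tautomers of A7 are mirror images, so A7 racemises by proton shift. In the forward key step a chiral bis(oxazoline) complex of Cu(OTf)2 binds the C1-formyl/C8-carbonyl chelate of one of these tautomers. The 2-methoxydiene A8 adds across O2 and C4a with its enol-ether double bond, and loss of the alkoxy group gives the 4H-pyran A6.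
- For: chelate-controlled hetero-Diels–Alder reactions of this kind have strong precedent with such divalent copper complexes, and a dynamic resolution can in principle convert all material. The pyran ring and side chain also arrive in the stereodetermining step. On precedent and convergence this alternative is stronger.
- Against: the C5 formyl group is a sacrificial carbon that must be introduced and later removed from a sensitive 4H-pyran before C4a–C5 can be dehydrogenated. The catalyst must distinguish enantiomers that differ only at C7, while the centre it controls best (C4a) is discarded. A7 requires an acyloxylative dearomatisation with the hindered carboxylate. A8 can also react as a 4π component.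
- Comparison: the chosen route needs no extra formyl group. Its pyran annulation (step 9) is the same kind of bond construction but carries no stereochemical duty, because C7 is already fixed in 16.

Key step: step 5

**Remark on the chemistry:** 10, 11 and 18 are β-dicarbonyl compounds written in one tautomeric form. 17, 18 and 19 are expected as mixtures of C4a epimers, a centre that step 10 removes.

## Route

Step 1
Reactants: 1 orsellinic acid
Product: 3 2,4-bis(methoxymethoxy)-6-methylbenzoic acid, via methoxymethyl ester 2 (not isolated)
Conditions: MOMCl, iPr2NEt, CH2Cl2, 0 °C → rt; then LiOH, THF/H2O, rt; cold dilute HCl to pH 4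
Reagents that add atoms: chloromethyl methyl ether COCCl; lithium hydroxide [Li+].[OH-] (oxygen of the carboxyl group on acyl–oxygen cleavage)
Why: Both phenols and the carboxylate are alkylated under amine base (Williamson-type O-alkylation), then only the labile acetal ester is saponified, since aryl methoxymethyl ethers are inert to hydroxide. The acidification is kept cold and short so that the aryl acetals survive.

Step 2
Reactants: 3 2,4-bis(methoxymethoxy)-6-methylbenzoic acid, 4 (diacetoxyiodo)benzene, 5 3-methylpentane-2,4-dione
Product: 7 3-methyl-2,4-dioxopentan-3-yl 2,4-bis(methoxymethoxy)-6-methylbenzoate, via bis(aroyloxy)iodobenzene 6 (not isolated)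
Conditions: 3 (2.1 equiv), PhI(OAc)2, PhCl, 50 °C, reduced pressure (−AcOH); then 5, MeCN, rt → 40 °C, dark
Reagents that add atoms: none
Why: The acetate ligands on trivalent iodine are exchanged for the carboxylate of 3 as acetic acid is pumped off; the enol of 5 then attacks iodine and the carboxylate is transferred to C3 with loss of iodobenzene (α-acyloxylation of 1,3-dicarbonyl compounds with [bis(acyloxy)iodo]arenes). The new quaternary carbon bears two identical acetyl groups and is not stereogenic; the second equivalent of 3 is recovered by base extraction.

Step 3
Reactants: 7 3-methyl-2,4-dioxopentan-3-yl 2,4-bis(methoxymethoxy)-6-methylbenzoate, 8 N,N-dimethylformamide dimethyl acetal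
Product: 9 (1E,6E)-1,7-bis(dimethylamino)-4-methyl-3,5-dioxohepta-1,6-dien-4-yl 2,4-bis(methoxymethoxy)-6-methylbenzoate
Conditions: 8 (6 equiv), toluene, 90 °C, N2 sweep
Reagents that add atoms: none
Why: Condensation of methyl ketones with an amide acetal gives (E)-β-dimethylaminoenones; the two methyl groups are the only enolisable positions of 7 because the central carbon is fully substituted. The doubly ortho-substituted tertiary benzoate is too hindered to be cleaved by the methanol and amine present.

Step 4
Reactants: 9 (1E,6E)-1,7-bis(dimethylamino)-4-methyl-3,5-dioxohepta-1,6-dien-4-yl 2,4-bis(methoxymethoxy)-6-methylbenzoate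
Product: 10 4-methyl-1,3,5,7-tetraoxoheptan-4-yl 2,4-bis(methoxymethoxy)-6-methylbenzoate
Conditions: 1 M aq HCl, THF, 0 °C, 20 min; extraction, acid wash, used at once
Reagents that add atoms: water O
Why: Acid hydrolysis of the vinylogous amides (C-protonation, addition of water to the iminium ion, loss of dimethylamine) should give the β-keto aldehyde as its chelated bis(hydroxymethylene) tautomer. Short contact with cold acid and an acid wash remove the achiral amine, which would otherwise catalyse a racemic ring closure; 10 is not stored.

Step 5
Reactants: 10 4-methyl-1,3,5,7-tetraoxoheptan-4-yl 2,4-bis(methoxymethoxy)-6-methylbenzoate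
Product: 11 (S)-5-formyl-2-hydroxy-1-methyl-6-oxocyclohexa-2,4-dien-1-yl 2,4-bis(methoxymethoxy)-6-methylbenzoate
Conditions: α,α-diphenylprolinol tert-butyldimethylsilyl ether (20 mol%, the antipode that delivers (S)-11), PhCO2H (20 mol%), water-saturated CHCl3 (0.02 M), 0 °C; then 0.5 M aq HCl wash
Reagents that add atoms: none
Why: Proposed new method: the secondary amine condenses reversibly with either hydroxymethylene terminus of 10 to give an (E)-enaminone whose α-carbon (C8a) is nucleophilic, and this carbon adds to the formyl carbon of the other arm (C4a) in a 6-(enolexo)-exo-trig closure that forms the C8a–C4a bond and the carbocycle C4a–C5–C6–C7–C8–C8a. The nitrogen lone pair then expels the C4a hydroxyl, C5 loses a proton, and hydrolysis (or transfer of the amine to fresh 10) releases 11 as the formyl dienol. The closest known reactions are the amine-catalysed desymmetrising intramolecular aldol condensations of prochiral triketones (Hajos–Parrish type) and the amine-catalysed 6-enolexo aldolisation of heptanedials; a pair of formylacetyl arms, which react through a vinylogous amide and an enolised aldehyde, has not been used in them. No bond to C7 is made: C7 becomes stereogenic because the catalyst-bound arm becomes C8–C8a–C1 and the other arm becomes C6–C5–C4a, so its configuration is set by the stereocentre of the catalyst (reagent control). The diaryl(silyloxy)methyl group blocks one face of the enaminone, closure on the open face folds the chain into a half-chair with C7 as the flap, and the two diastereomeric enaminones then place either the methyl group or the much larger doubly ortho-substituted aroyloxy group on the inside of the fold, which is the handle for discrimination. Provided that the two mono-enaminones interconvert through 10 faster than they cyclise, the faster-closing one drains the pool. The sense of induction cannot be derived with confidence: the (S)-product is drawn, and the catalyst enantiomer that delivers it would be fixed by a pilot run, both antipodes being available. The step needs the catalysed path to outrun the uncatalysed closure, which low temperature, high dilution and the rigorous removal of dimethylamine from 10 are meant to secure.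

Step 6
Reactants: 12 cis-1,4-diacetoxybut-2-ene, 13 methyl vinyl ketone
Product: 14 (E)-5-acetoxypent-3-en-2-one
Conditions: second-generation Hoveyda–Grubbs catalyst (2 mol%), 13 (4 equiv), CH2Cl2, 40 °C
Reagents that add atoms: none
Why: Olefin cross-metathesis between an allylic acetate alkene and an electron-poor vinyl ketone is selective for the cross product and for the (E)-enone; each molecule of 12 delivers two of 14 and ethene escapes.

Step 7
Reactants: 14 (E)-5-acetoxypent-3-en-2-one
Product: 15 (E)-4-(tert-butyldimethylsilyloxy)penta-2,4-dienyl acetate
Conditions: TBSOTf, Et3N, Et2O, 0 °C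
Reagents that add atoms: tert-butyldimethylsilyl trifluoromethanesulfonate CC(C)(C)[Si](C)(C)OS(=O)(=O)C(F)(F)F
Why: Soft enolisation with a silyl triflate and a tertiary amine removes a proton from the methyl group and gives the cross-conjugated 2-silyloxydiene with the alkene geometry unchanged (silyl enol ether formation). γ-Deprotonation of an (E)-enone is kinetically disfavoured, so the linear dienol ether should be minor.

Step 8
Reactants: 11 (S)-5-formyl-2-hydroxy-1-methyl-6-oxocyclohexa-2,4-dien-1-yl 2,4-bis(methoxymethoxy)-6-methylbenzoate
Product: 16 (S)-2-(tert-butyldimethylsilyloxy)-5-formyl-1-methyl-6-oxocyclohexa-2,4-dien-1-yl 2,4-bis(methoxymethoxy)-6-methylbenzoate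
Conditions: TBSCl, Et3N, CH2Cl2, 0 °C; filtration, evaporation, used directly
Reagents that add atoms: tert-butyldimethylsilyl chloride CC(C)(C)[Si](C)(C)Cl
Why: 11 is a vinylogous carboxylic acid and is silylated on oxygen like an acid (O-silylation), which removes the proton that would destroy 15 in step 9. The product is written as the O6 ether; an O1-silylated isomer would keep C4a as the electrophilic carbon.

Step 9
Reactants: 16 (S)-2-(tert-butyldimethylsilyloxy)-5-formyl-1-methyl-6-oxocyclohexa-2,4-dien-1-yl 2,4-bis(methoxymethoxy)-6-methylbenzoate, 15 (E)-4-(tert-butyldimethylsilyloxy)penta-2,4-dienyl acetate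
Product: 19 (7S)-3-[(E)-3-acetoxyprop-1-enyl]-6-(tert-butyldimethylsilyloxy)-7-methyl-8-oxo-7,8-dihydro-4aH-isochromen-7-yl 2,4-bis(methoxymethoxy)-6-methylbenzoate (C4a epimers), via bis-silyl Michael adduct 17 (not isolated), via hydroxymethylene ketone 18 (not isolated)
Conditions: Yb(OTf)3 (10 mol%), CH2Cl2, −20 °C; aq NH4Cl; then PPTS, toluene, 4 Å MS, 50 °C
Reagents that add atoms: none
Why: Yb(OTf)3 chelates the C1 and C8 carbonyls of 16 and the terminal CH2 of 15 adds to C4a (Mukaiyama–Michael addition to an alkylidene 1,3-dicarbonyl compound) to give 17; work-up frees the C1 enol (18), whose oxygen adds to the C3 ketone, and the hemiketal is dehydrated to the 4H-pyran (cyclodehydration of a 1,5-dicarbonyl compound). Only the formyl oxygen can close the ring, because closure from O8 would require a bridgehead double bond. The new C4a centre is not controlled and is removed in step 10; C7 is not touched.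

Step 10
Reactants: 19 (7S)-3-[(E)-3-acetoxyprop-1-enyl]-6-(tert-butyldimethylsilyloxy)-7-methyl-8-oxo-7,8-dihydro-4aH-isochromen-7-yl 2,4-bis(methoxymethoxy)-6-methylbenzoate
Product: 20 (7S)-3-[(E)-3-acetoxyprop-1-enyl]-7-methyl-6,8-dioxo-7,8-dihydro-6H-isochromen-7-yl 2,4-bis(methoxymethoxy)-6-methylbenzoate
Conditions: DDQ (1.1 equiv), NaHCO3 (solid), CH2Cl2, −20 → 0 °C
Reagents that add atoms: none
Why: DDQ abstracts hydride from C4a, which is allylic to both enol-ether double bonds of the 4H-pyran and to the C5=C6 silyl enol ether, and the cation loses the silyl group from O6 to give the C4a=C5–C6=O enone (DDQ dehydrogenation of silyl enol ethers; oxidation of 4H-pyrans). C7 is quaternary and unaffected.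

Step 11
Reactants: 20 (7S)-3-[(E)-3-acetoxyprop-1-enyl]-7-methyl-6,8-dioxo-7,8-dihydro-6H-isochromen-7-yl 2,4-bis(methoxymethoxy)-6-methylbenzoate
Product: 21 (7S)-3-[(E)-3-acetoxyprop-1-enyl]-7-methyl-6,8-dioxo-7,8-dihydro-6H-isochromen-7-yl 2,4-dihydroxy-6-methylbenzoate
Conditions: TFA/CH2Cl2 (1:4), trace H2O, 0 °C → rt
Reagents that add atoms: none
Why: Acid cleaves the two aryl methoxymethyl acetals through oxocarbenium ions (acetal hydrolysis), the chelated ortho ether first. The tertiary ester cannot ionise at C7 between two carbonyls, the primary allylic acetate and the pyranoquinone tolerate brief cold acid, and no base or nucleophile is present.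

## Compound list

1 | orsellinic acid (2,4-dihydroxy-6-methylbenzoic acid) | Cc1cc(O)cc(O)c1C(=O)O | starting material
2 | methoxymethyl 2,4-bis(methoxymethoxy)-6-methylbenzoate | COCOC(=O)c1c(C)cc(OCOC)cc1OCOC | intermediate (not isolated)
3 | 2,4-bis(methoxymethoxy)-6-methylbenzoic acid | Cc1cc(OCOC)cc(OCOC)c1C(=O)O | intermediate
4 | (diacetoxyiodo)benzene, PhI(OAc)2 | CC(=O)OI(OC(C)=O)c1ccccc1 | starting material
5 | 3-methylpentane-2,4-dione | CC(=O)C(C)C(C)=O | starting material
6 | bis[2,4-bis(methoxymethoxy)-6-methylbenzoyloxy](phenyl)-λ3-iodane | c1ccccc1I(OC(=O)c2c(C)cc(OCOC)cc2OCOC)OC(=O)c3c(C)cc(OCOC)cc3OCOC | intermediate (not isolated)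
7 | 3-methyl-2,4-dioxopentan-3-yl 2,4-bis(methoxymethoxy)-6-methylbenzoate | CC(=O)C(C)(OC(=O)c1c(C)cc(OCOC)cc1OCOC)C(C)=O | intermediate
8 | N,N-dimethylformamide dimethyl acetal | COC(OC)N(C)C | starting material
9 | (1E,6E)-1,7-bis(dimethylamino)-4-methyl-3,5-dioxohepta-1,6-dien-4-yl 2,4-bis(methoxymethoxy)-6-methylbenzoate | CN(C)/C=C/C(=O)C(C)(OC(=O)c1c(C)cc(OCOC)cc1OCOC)C(=O)/C=C/N(C)C | intermediate
10 | 4-methyl-1,3,5,7-tetraoxoheptan-4-yl 2,4-bis(methoxymethoxy)-6-methylbenzoate (bis-enol in solution) | O=CCC(=O)C(C)(OC(=O)c1c(C)cc(OCOC)cc1OCOC)C(=O)CC=O | intermediate
11 | (S)-5-formyl-2-hydroxy-1-methyl-6-oxocyclohexa-2,4-dien-1-yl 2,4-bis(methoxymethoxy)-6-methylbenzoate | O=CC1=CC=C(O)[C@](C)(OC(=O)c2c(C)cc(OCOC)cc2OCOC)C1=O | intermediate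
12 | cis-1,4-diacetoxybut-2-ene | CC(=O)OC/C=C\COC(C)=O | starting material
13 | methyl vinyl ketone (but-3-en-2-one) | CC(=O)C=C | starting material
14 | (E)-5-acetoxypent-3-en-2-one | CC(=O)OC/C=C/C(C)=O | intermediate
15 | (E)-4-(tert-butyldimethylsilyloxy)penta-2,4-dienyl acetate | CC(=O)OC/C=C/C(=C)O[Si](C)(C)C(C)(C)C | intermediate
16 | (S)-2-(tert-butyldimethylsilyloxy)-5-formyl-1-methyl-6-oxocyclohexa-2,4-dien-1-yl 2,4-bis(methoxymethoxy)-6-methylbenzoate | O=CC1=CC=C(O[Si](C)(C)C(C)(C)C)[C@](C)(OC(=O)c2c(C)cc(OCOC)cc2OCOC)C1=O | intermediate
17 | (1S)-4-[(E)-5-acetoxy-2-oxopent-3-enyl]-2-(tert-butyldimethylsilyloxy)-5-[(tert-butyldimethylsilyloxy)methylidene]-1-methyl-6-oxocyclohex-2-en-1-yl 2,4-bis(methoxymethoxy)-6-methylbenzoate (C4 epimers, ring numbering of the cyclohexene) | CC(=O)OC/C=C/C(=O)CC1C=C(O[Si](C)(C)C(C)(C)C)[C@](C)(OC(=O)c2c(C)cc(OCOC)cc2OCOC)C(=O)C1=CO[Si](C)(C)C(C)(C)C | intermediate (not isolated)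
18 | (1S)-4-[(E)-5-acetoxy-2-oxopent-3-enyl]-2-(tert-butyldimethylsilyloxy)-5-(hydroxymethylidene)-1-methyl-6-oxocyclohex-2-en-1-yl 2,4-bis(methoxymethoxy)-6-methylbenzoate (C4 epimers) | CC(=O)OC/C=C/C(=O)CC1C=C(O[Si](C)(C)C(C)(C)C)[C@](C)(OC(=O)c2c(C)cc(OCOC)cc2OCOC)C(=O)C1=CO | intermediate (not isolated)
19 | (7S)-3-[(E)-3-acetoxyprop-1-enyl]-6-(tert-butyldimethylsilyloxy)-7-methyl-8-oxo-7,8-dihydro-4aH-isochromen-7-yl 2,4-bis(methoxymethoxy)-6-methylbenzoate (C4a epimers) | CC(=O)OC/C=C/C1=CC2C=C(O[Si](C)(C)C(C)(C)C)[C@](C)(OC(=O)c3c(C)cc(OCOC)cc3OCOC)C(=O)C2=CO1 | intermediate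
20 | (7S)-3-[(E)-3-acetoxyprop-1-enyl]-7-methyl-6,8-dioxo-7,8-dihydro-6H-isochromen-7-yl 2,4-bis(methoxymethoxy)-6-methylbenzoate | CC(=O)OC/C=C/C1=CC2=CC(=O)[C@](C)(OC(=O)c3c(C)cc(OCOC)cc3OCOC)C(=O)C2=CO1 | intermediate
21 | (7S)-3-[(E)-3-acetoxyprop-1-enyl]-7-methyl-6,8-dioxo-7,8-dihydro-6H-isochromen-7-yl 2,4-dihydroxy-6-methylbenzoate | CC(=O)OC/C=C/C1=CC2=CC(=O)[C@](C)(OC(=O)c3c(C)cc(O)cc3O)C(=O)C2=CO1 | target

## Step count and risk

Total step count: 11. Longest linear sequence: 9 steps (steps 1, 2, 3, 4, 5, 8, 9, 10, 11, from 1); steps 6 and 7 form the side branch to 15.

**Step 5 (key step).** The most likely failure is insufficient differentiation of the two enantiotopic arms.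
- The vinylogous amide is a weak carbon nucleophile, so the chiral pathway may be slow enough for an uncatalysed closure to compete. That background closure can be promoted by the acidity of 10 itself or by residual dimethylamine.
- The catalyst may also be sequestered as the stable vinylogous amide of 11, which would stall turnover.
- Fallback by known chemistry: the quinol ester is reached by acyloxylative dearomatisation (Wessely type) and then resolved. The fallback sets out from 3 and 4, which give iodane 6 as in step 2. Iodane 6 is allowed to react in MeCN at 0 °C with commercial 2,4-dihydroxy-3-methylbenzaldehyde F1. The carboxylate is delivered to the methyl-bearing ring carbon between the two hydroxyls, giving the racemic quinol ester F2. Preparative chromatography of F2 on a chiral stationary phase (amylose tris(3,5-dimethylphenylcarbamate)) returns the route at 11.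

**Step 9.** The most likely failure is reaction of 15 in the wrong mode: carbocyclic [4+2] addition across C4a=C8a, 1,2-addition to the formyl group, or Lewis-acid ionisation of its allylic acetate. Incomplete dehydration of the hemiketal is a second risk.
- Fallback: an uncatalysed inverse-electron-demand hetero-Diels–Alder reaction with an alkyl enol ether. It sets out from 14 and 16. Enone 14 is converted with HC(OMe)3 and catalytic PPTS in MeOH into (E)-4,4-dimethoxypent-2-enyl acetate F3. Elimination with TMSOTf and iPr2NEt gives (E)-4-methoxypenta-2,4-dienyl acetate F4 (the diene A8 of alternative 3). Heating 16 with F4 in toluene at 60 °C should give the 3-methoxy-3,4-dihydropyran cycloadduct F5 through the O=C1–C8a=C4a heterodiene. PPTS then removes methanol and the route is rejoined at 19.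

**Step 2.** The most likely failure is slow transfer of the hindered carboxylate to a tertiary carbon, so that the iodane is consumed by oxidative side reactions of the enol or by decarboxylation.
- Fallback: polar substitution in place of oxidative coupling, from 5. Chlorination with SO2Cl2 in CH2Cl2 at 0 °C gives 3-chloro-3-methylpentane-2,4-dione F6. Displacement of chloride by the carboxylate of 3 (Cs2CO3, DMF, rt) returns the route at 7.

**Step 3.** The most likely failure is retro-Claisen loss of an acetyl group: methoxide or dimethylamine attacks a carbonyl of the non-enolisable 1,3-diketone faster than the second condensation occurs.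
- Fallback: a one-carbon extension on the acid side, from 7. TMSOTf and Et3N give the bis(trimethylsilyl enol ether) F7. Reaction of F7 with HC(OMe)3 and BF3·OEt2 at −78 °C gives the bis(β-keto dimethyl acetal) F8. Mild hydrolysis (PPTS, wet acetone) returns the route at 10, bypassing 9 and step 4. This detour also removes the secondary amine from the sequence, and with it one source of racemic background in step 5.

**Step 11.** The most likely failure is acid damage to the finished chromophore or ionisation of the allylic acetate during the longer exposure that the slower para acetal requires.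
- Fallback: reverse the order of the last two operations, from 19. TFA in wet CH2Cl2 removes both acetals and the silyl enol ether on the less sensitive dihydro compound, giving the 4a,5-dihydro diphenol F9. DDQ dehydrogenation of F9 across C4a–C5 then gives 21 directly.

## Further compounds

F1 | step 5 | 2,4-dihydroxy-3-methylbenzaldehyde | Cc1c(O)ccc(C=O)c1O
F2 | step 5 | racemic 5-formyl-2-hydroxy-1-methyl-6-oxocyclohexa-2,4-dien-1-yl 2,4-bis(methoxymethoxy)-6-methylbenzoate | O=CC1=CC=C(O)C(C)(OC(=O)c2c(C)cc(OCOC)cc2OCOC)C1=O
F3 | step 9 | (E)-4,4-dimethoxypent-2-enyl acetate | CC(=O)OC/C=C/C(C)(OC)OC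
F4 | step 9 | (E)-4-methoxypenta-2,4-dienyl acetate | CC(=O)OC/C=C/C(=C)OC
F5 | step 9 | (7S)-3-[(E)-3-acetoxyprop-1-enyl]-6-(tert-butyldimethylsilyloxy)-3-methoxy-7-methyl-8-oxo-3,4,4a,7-tetrahydro-8H-isochromen-7-yl 2,4-bis(methoxymethoxy)-6-methylbenzoate (C3 and C4a epimers) | CC(=O)OC/C=C/C1(OC)CC2C=C(O[Si](C)(C)C(C)(C)C)[C@](C)(OC(=O)c3c(C)cc(OCOC)cc3OCOC)C(=O)C2=CO1
F6 | step 2 | 3-chloro-3-methylpentane-2,4-dione | CC(=O)C(C)(Cl)C(C)=O
F7 | step 3 | 3-methyl-2,4-bis(trimethylsilyloxy)penta-1,4-dien-3-yl 2,4-bis(methoxymethoxy)-6-methylbenzoate | C=C(O[Si](C)(C)C)C(C)(OC(=O)c1c(C)cc(OCOC)cc1OCOC)C(=C)O[Si](C)(C)C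
F8 | step 3 | 1,1,7,7-tetramethoxy-4-methyl-3,5-dioxoheptan-4-yl 2,4-bis(methoxymethoxy)-6-methylbenzoate | COC(OC)CC(=O)C(C)(OC(=O)c1c(C)cc(OCOC)cc1OCOC)C(=O)CC(OC)OC
F9 | step 11 | (7S)-3-[(E)-3-acetoxyprop-1-enyl]-7-methyl-6,8-dioxo-5,6,7,8-tetrahydro-4aH-isochromen-7-yl 2,4-dihydroxy-6-methylbenzoate (C4a epimers) | CC(=O)OC/C=C/C1=CC2CC(=O)[C@](C)(OC(=O)c3c(C)cc(O)cc3O)C(=O)C2=CO1
A1 | alternative 1 | (7S)-3-[(E)-3-acetoxyprop-1-enyl]-7-methyl-6,8-dioxo-7,8-dihydro-6H-isochromen-7-yl 2-methyl-4,6-bis(trimethylsilyloxy)benzoate | CC(=O)OC/C=C/C1=CC2=CC(=O)[C@](C)(OC(=O)c3c(C)cc(O[Si](C)(C)C)cc3O[Si](C)(C)C)C(=O)C2=CO1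
A2 | alternative 1 | (7S)-3-[(E)-3-acetoxyprop-1-enyl]-7-methyl-6,8-dioxo-7,8-dihydro-6H-isochromen-7-yl but-2-ynoate | CC(=O)OC/C=C/C1=CC2=CC(=O)[C@](C)(OC(=O)C#CC)C(=O)C2=CO1
A3 | alternative 1 | 1,3-bis(trimethylsilyloxy)-5,5-dimethylcyclohexa-1,3-diene | C[Si](C)(C)OC1=CC(O[Si](C)(C)C)=CC(C)(C)C1
A4 | alternative 2 | (E)-3-[(7S)-7-hydroxy-7-methyl-6,8-dioxo-7,8-dihydro-6H-isochromen-3-yl]prop-2-enyl acetate | CC(=O)OC/C=C/C1=CC2=CC(=O)[C@](C)(O)C(=O)C2=CO1
A5 | alternative 2 | (E)-3-[4-(2,3-dioxobutylidene)-5-formyl-4H-pyran-2-yl]prop-2-enyl acetate | CC(=O)C(=O)C=C1C=C(/C=C/COC(C)=O)OC=C1C=O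
A6 | alternative 3 | (E)-3-[(4aS,7S)-7-{[2,4-bis(methoxymethoxy)-6-methylbenzoyl]oxy}-5-formyl-6-hydroxy-7-methyl-8-oxo-7,8-dihydro-4aH-isochromen-3-yl]prop-2-enyl acetate | CC(=O)OC/C=C/C1=C[C@H]2C(C=O)=C(O)[C@](C)(OC(=O)c3c(C)cc(OCOC)cc3OCOC)C(=O)C2=CO1
A7 | alternative 3 | 3,5-diformyl-2-hydroxy-1-methyl-6-oxocyclohexa-2,4-dien-1-yl 2,4-bis(methoxymethoxy)-6-methylbenzoate (racemising by tautomerism) | O=CC1=CC(C=O)=C(O)C(C)(OC(=O)c2c(C)cc(OCOC)cc2OCOC)C1=O
A8 | alternative 3 | (E)-4-methoxypenta-2,4-dienyl acetate | CC(=O)OC/C=C/C(=C)OC
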